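**Retrosynthetic overview**
1. Target ⇒ E-chalcone by selective 1,4-reduction of the enone; chalcone ⇒ prenylated hydroxychromene aldehyde + 2,4-dihydroxyacetophenone (Claisen–Schmidt).
2. Prenylated aldehyde ⇒ 8-hydroxychromene aldehyde: the prenyl unit enters through an aryl C–O bond (tertiary 1,1-dimethylallyl ether at O8) and moves to C7 by a [3,3] shift.
3. 8-Hydroxychromene aldehyde ⇒ 3,4-dihydroxybenzaldehyde: site-selective C–O bond at the 4-OH (tertiary propargylic ether), then propargyl Claisen and oxa-6π electrocyclisation, which closes the pyran ring through its C–O bond.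
4. Ring order: ring B (the catechol benzene ring) is bought, the pyran ring is the only ring made (first step), ring A is bought and attached last.

Assumption: the target has no stereocentre (it is achiral), so the "single enantiomer" is the compound itself; the only stereo-elements on the way are the cis ring alkene of the chromene and the E-enone of the chalcone intermediate.

**Step 1**
Reactants: 1 protocatechualdehyde (3,4-dihydroxybenzaldehyde); 2 tertiary propargylic chloride (3-chloro-3-methylbut-1-yne)
Product: 5 hydroxychromene aldehyde (8-hydroxy-2,2-dimethyl-2H-chromene-6-carbaldehyde), via propargyl ether 3 (not isolated), via o-quinone methide 4 (not isolated)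
Conditions: CuCl2·2H2O (1 mol %), DBU (1.1 equiv), MeCN, 0 °C; aq. NH4Cl wash, solvent switch; PhNEt2, 190 °C
Reagents that add atoms: 3-chloro-3-methylbut-1-yne (compound 2), C#CC(C)(C)Cl
Why: One equivalent of base ionises only the more acidic para-formyl 4-OH, which captures the Cu-activated propargylic electrophile from 2 (copper-catalysed propargylic etherification) to give 3; its thermal aromatic propargyl Claisen rearrangement to C5 (the only free ortho carbon) and a 1,5-H shift give the (Z)-o-quinone methide 4, which closes the pyran ring by C–O bond formation in an oxa-6π electrocyclisation (no stereocentre is formed).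

**Step 2**
Reactants: 5 hydroxychromene aldehyde (8-hydroxy-2,2-dimethyl-2H-chromene-6-carbaldehyde); 6 dimethylallene (3-methylbuta-1,2-diene)
Product: 8 prenylated chromene aldehyde (8-hydroxy-2,2-dimethyl-7-(3-methylbut-2-en-1-yl)-2H-chromene-6-carbaldehyde), via tert-prenyl ether 7 (not isolated)
Conditions: Pd(PPh3)4 (5 mol %), 6 (1.5 equiv), THF, 25 °C; SiO2 plug, solvent switch; o-xylene, 130 °C
Reagents that add atoms: 3-methylbuta-1,2-diene (compound 6), CC(C)=C=C
Why: Proposed new method: zerovalent palladium is protonated by the acidic phenol 5 to a Pd–H/phenoxide pair, the Pd–H adds to the central carbon of the allene to give the (1,1-dimethylallyl)Pd cation, and under kinetic control the phenoxide collapses onto the tertiary terminus to form the quaternary C–O bond of 7 with no leaving group and no by-product; heating then drives the aromatic Claisen rearrangement from O8 to C7 (the only free ortho carbon) with allylic inversion to the prenyl group. The closest known reaction types are the palladium-catalysed addition of acidic pronucleophiles across allenes and 1,3-dienes, and the palladium-catalysed decarboxylative O-(1,1-dimethylallyl)ation of phenols with tertiary allylic carbonates, which passes through the same π-allyl ion pair; to my knowledge the addition of a phenol O–H across 1,1-dimethylallene to a tertiary aryl ether, relayed into a Claisen shift, has not been described.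

**Step 3**
Reactants: 8 prenylated chromene aldehyde (8-hydroxy-2,2-dimethyl-7-(3-methylbut-2-en-1-yl)-2H-chromene-6-carbaldehyde); 9 resacetophenone (1-(2,4-dihydroxyphenyl)ethan-1-one)
Product: 10 chalcone ((2E)-1-(2,4-dihydroxyphenyl)-3-[8-hydroxy-2,2-dimethyl-7-(3-methylbut-2-en-1-yl)-2H-chromen-6-yl]prop-2-en-1-one)
Conditions: LiN(SiMe3)2 (5 equiv), THF, −78 °C to 25 °C; then 1 M HCl to pH 4, 0 °C
Reagents that add atoms: none
Why: Excess LiN(SiMe3)2 turns all three phenols into lithium phenoxides and the methyl ketone into its enolate, so the Claisen–Schmidt aldol condensation runs without protecting groups, and E1cB loss of hydroxide gives the thermodynamically preferred E-enone (no stereocentre is formed).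

**Step 4**
Reactants: 10 chalcone ((2E)-1-(2,4-dihydroxyphenyl)-3-[8-hydroxy-2,2-dimethyl-7-(3-methylbut-2-en-1-yl)-2H-chromen-6-yl]prop-2-en-1-one)
Product: 11 target dihydrochalcone (1-(2,4-dihydroxyphenyl)-3-[8-hydroxy-2,2-dimethyl-7-(3-methylbut-2-en-1-yl)-2H-chromen-6-yl]propan-1-one)
Conditions: [(Ph3P)CuH]6 (5 mol %), PhMe2SiH (5 equiv), PhMe, 25 °C; then K2CO3 (0.2 equiv), MeOH, 25 °C
Reagents that add atoms: none
Why: The Cu–H catalyst delivers hydride only to the β-carbon of the polarised enone (Stryker-type catalytic conjugate reduction), leaving the trisubstituted prenyl alkene and the chromene alkene untouched; the phenols are silylated in the flask and freed again by methanolysis (no stereocentre is formed).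

**Compound list**
1 | 3,4-dihydroxybenzaldehyde | O=Cc1ccc(O)c(O)c1 | starting material
2 | 3-chloro-3-methylbut-1-yne | C#CC(C)(C)Cl | starting material
3 | 3-hydroxy-4-[(2-methylbut-3-yn-2-yl)oxy]benzaldehyde | C#CC(C)(C)Oc1ccc(C=O)cc1O | intermediate
4 | (3Z)-5-hydroxy-3-(3-methylbut-2-en-1-ylidene)-4-oxocyclohexa-1,5-diene-1-carbaldehyde | CC(C)=C/C=C1/C=C(C=O)C=C(O)C1=O | intermediate
5 | 8-hydroxy-2,2-dimethyl-2H-chromene-6-carbaldehyde | CC1(C)C=Cc2cc(C=O)cc(O)c2O1 | intermediate
6 | 3-methylbuta-1,2-diene | CC(C)=C=C | starting material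
7 | 2,2-dimethyl-8-[(2-methylbut-3-en-2-yl)oxy]-2H-chromene-6-carbaldehyde | CC1(C)C=Cc2cc(C=O)cc(OC(C)(C)C=C)c2O1 | intermediate
8 | 8-hydroxy-2,2-dimethyl-7-(3-methylbut-2-en-1-yl)-2H-chromene-6-carbaldehyde | CC(C)=CCc1c(C=O)cc2C=CC(C)(C)Oc2c1O | intermediate
9 | 1-(2,4-dihydroxyphenyl)ethan-1-one | CC(=O)c1ccc(O)cc1O | starting material
10 | (2E)-1-(2,4-dihydroxyphenyl)-3-[8-hydroxy-2,2-dimethyl-7-(3-methylbut-2-en-1-yl)-2H-chromen-6-yl]prop-2-en-1-one | CC(C)=CCc1c(/C=C/C(=O)c2ccc(O)cc2O)cc2C=CC(C)(C)Oc2c1O | intermediate
11 | 1-(2,4-dihydroxyphenyl)-3-[8-hydroxy-2,2-dimethyl-7-(3-methylbut-2-en-1-yl)-2H-chromen-6-yl]propan-1-one | CC(C)=CCc1c(CCC(=O)c2ccc(O)cc2O)cc2C=CC(C)(C)Oc2c1O | target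

**Step count and risks**
Total step count: 4. Longest linear sequence: 4 steps (from 1 to 11).

The three steps most likely to fail are steps 2, 3 and 4.

For step 2, the proposed Pd–H etherification may give the linear prenyl ether or C-allylation, or may not turn over with this phenol. The fallback is known chemistry and sets out from 5. 2-Methylbut-3-en-2-ol is converted with n-BuLi and Boc2O in THF into tert-butyl 2-methylbut-3-en-2-yl carbonate F1. Compound 5 is then treated with F1 and Pd(PPh3)4 (2 mol %) in THF at 0 °C, the established decarboxylative O-(1,1-dimethylallyl)ation of phenols. This gives the same ether 7, where the route is rejoined; the Claisen shift in o-xylene at 130 °C then leads to 8 as before.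

For step 3, the unprotected condensation may stall, because the polyanionic enolate is deactivated and the aldehyde is hindered and electron-rich. The fallback switches to a protecting-group approach and sets out from 9 and 8. Compound 9 with MOMCl and K2CO3 in acetone gives 1-[2-hydroxy-4-(methoxymethoxy)phenyl]ethan-1-one F2. Compound 8 with MOMCl and i-Pr2NEt in CH2Cl2 gives 8-(methoxymethoxy)-2,2-dimethyl-7-(3-methylbut-2-en-1-yl)-2H-chromene-6-carbaldehyde F3. Classical Claisen–Schmidt condensation of F2 and F3 (KOH, EtOH–H2O, 25 °C) gives (2E)-1-[2-hydroxy-4-(methoxymethoxy)phenyl]-3-[8-(methoxymethoxy)-2,2-dimethyl-7-(3-methylbut-2-en-1-yl)-2H-chromen-6-yl]prop-2-en-1-one F4. Mild acid (catalytic p-TsOH·H2O, MeOH, 40 °C, kept short so the prenyl phenol does not cyclise) removes both MOM groups and returns to the route at 10.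

For step 4, the three free phenols may slow the Cu–H catalyst, or the aryl ketone may be over-reduced. The fallback avoids the enone reduction altogether and sets out from 8. NaBH4 in MeOH at 0 °C gives 6-(hydroxymethyl)-2,2-dimethyl-7-(3-methylbut-2-en-1-yl)-2H-chromen-8-ol F5. Hydrogen-borrowing α-alkylation of 9 with F5 ([Cp*IrCl2]2 1 mol %, KOH 4 equiv, t-AmOH, 110 °C) then gives the saturated ketone directly, because the Ir–H formed by alcohol dehydrogenation reduces only the transient enone. This bypasses 10 and comes back to the route at 11.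

**Further compounds**
F1 | step 2 | tert-butyl 2-methylbut-3-en-2-yl carbonate | CC(C)(C)OC(=O)OC(C)(C)C=C
F2 | step 3 | 1-[2-hydroxy-4-(methoxymethoxy)phenyl]ethan-1-one | CC(=O)c1ccc(OCOC)cc1O
F3 | step 3 | 8-(methoxymethoxy)-2,2-dimethyl-7-(3-methylbut-2-en-1-yl)-2H-chromene-6-carbaldehyde | CC(C)=CCc1c(C=O)cc2C=CC(C)(C)Oc2c1OCOC
F4 | step 3 | (2E)-1-[2-hydroxy-4-(methoxymethoxy)phenyl]-3-[8-(methoxymethoxy)-2,2-dimethyl-7-(3-methylbut-2-en-1-yl)-2H-chromen-6-yl]prop-2-en-1-one | CC(C)=CCc1c(/C=C/C(=O)c2ccc(OCOC)cc2O)cc2C=CC(C)(C)Oc2c1OCOC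
F5 | step 4 | 6-(hydroxymethyl)-2,2-dimethyl-7-(3-methylbut-2-en-1-yl)-2H-chromen-8-ol | CC(C)=CCc1c(CO)cc2C=CC(C)(C)Oc2c1O
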